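The flavone is disconnected at the O1–C8a bond of ring C. A single anodic, hydrogen-evolving C–H/O–H coupling joins the enol oxygen on the ring B side of a 2-prenyloxy-1,3-diketone to C8a. This is the only free C–H carbon ortho to the acyl-bearing C4a of the oxidisable, trioxygenated ring A (ortho to the C8 methoxy group, meta to O5 and O7). The closure forms the pyranone with every substituent already in place. The precursor is the diaryl diketone carrying both prenyl ethers and bulky silyl ethers on the two ring A phenols, assembled by aldol addition and oxidation. Fluoride then unmasks the 5- and 7-hydroxyls.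

Key step: step 7

Remarks on the chemistry
- Target: 5,7-dihydroxy-8-methoxy-3-(prenyloxy)-2-[4-(prenyloxy)phenyl]-4H-chromen-4-one; prenyl = 3-methylbut-2-en-1-yl; it has no stereocentre.
- Closure site: C8a is ortho to C8 (OMe) and to C4a, para to C6–H, and meta, not para, to O5 and O7. In the ring A radical cation the charge sits mainly on the oxygen-bearing carbons, above all C5 and C8, which are para to each other. C8a is therefore not the intrinsically most electrophilic carbon, and the regiochemistry must come from the tether and from blocking the alternatives.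
- Precursor design: the ring A phenols are carried as triisopropylsilyl (TIPS) ethers rather than acetal-type ethers.
  - The bulky groups shield C5 against ipso attack, which would expel the oxygen substituent and give the 5-deoxy-6-methoxy isomer.
  - They flank C6–H against intermolecular aryl coupling.
  - They cannot leave the radical cation as a stabilised carbocation and should persist in the weakly nucleophilic fluoroalcohol.
  - They come off with buffered fluoride, so the aryl and enol prenyl ethers never meet mineral acid.
- Ring A source: a benzaldehyde that already carries the methoxy group avoids methylating one hydroxyl out of three, where the hydroxyl para to the carbonyl group, not the required one, would react first. The aldehyde enters the diketone directly.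
- Assumption: 2,4-dihydroxy-5-methoxybenzaldehyde (1) is taken as a catalogue compound.
- HFIP = 1,1,1,3,3,3-hexafluoropropan-2-ol.

Step 1
Reactants: 1 2,4-dihydroxy-5-methoxybenzaldehyde
Product: 2 5-methoxy-2,4-bis(triisopropylsilyloxy)benzaldehyde
Conditions: TIPSCl (2.4 equiv), imidazole, DMAP (cat.), DMF, 20 → 40 °C
Reagents that add atoms: chlorotri(propan-2-yl)silane (TIPSCl), CC(C)[Si](Cl)(C(C)C)C(C)C
Why: Imidazole-promoted O-silylation of both phenols (silyl ether formation); catalytic DMAP and mild warming should overcome the hydrogen bond between the 2-hydroxyl and the formyl group, which itself is inert.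

Step 2
Reactants: 3 4-bromophenol; 4 prenyl bromide (1-bromo-3-methylbut-2-ene)
Product: 5 1-bromo-4-(prenyloxy)benzene
Conditions: K2CO3, acetone, reflux
Reagents that add atoms: none
Why: Williamson ether synthesis, in which the phenoxide displaces bromide from the primary allylic halide by SN2 and O-alkylation should dominate in acetone.

Step 3
Reactants: 6 prenol (3-methylbut-2-en-1-ol); 7 2-chloro-N-methoxy-N-methylacetamide
Product: 9 N-methoxy-N-methyl-2-(prenyloxy)acetamide, via sodium prenoxide 8 (not isolated)
Conditions: NaH, THF, 0 °C; then 7, 0 → 20 °C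
Reagents that add atoms: none
Why: Williamson ether synthesis on an α-chloro amide, whose carbonyl group accelerates SN2 displacement while the N-methoxy-N-methyl amide resists attack by the alkoxide.

Step 4
Reactants: 5 1-bromo-4-(prenyloxy)benzene; 9 N-methoxy-N-methyl-2-(prenyloxy)acetamide
Product: 12 2-(prenyloxy)-1-[4-(prenyloxy)phenyl]ethan-1-one, via aryllithium 10 (not isolated), via lithium hemiaminal alkoxide 11 (not isolated)
Conditions: n-BuLi, THF, −78 °C; then 9, −78 → −20 °C; AcOH, H2O
Reagents that add atoms: none
Why: Bromine–lithium exchange followed by Weinreb ketone synthesis, in which the chelated tetrahedral adduct survives until the quench so that no tertiary alcohol should form, and the aryl prenyl ether is inert to n-BuLi at −78 °C.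

Step 5
Reactants: 12 2-(prenyloxy)-1-[4-(prenyloxy)phenyl]ethan-1-one; 2 5-methoxy-2,4-bis(triisopropylsilyloxy)benzaldehyde
Product: 14 3-hydroxy-3-[5-methoxy-2,4-bis(triisopropylsilyloxy)phenyl]-2-(prenyloxy)-1-[4-(prenyloxy)phenyl]propan-1-one (racemic syn/anti mixture), via lithium enolate 13 (not isolated)
Conditions: LiN(SiMe3)2, THF, −78 °C; then 2, −78 °C; AcOH at −78 °C
Reagents that add atoms: none
Why: Aldol addition of a lithium enolate, where the ketone has one enolisable position and the aldehyde none so only the cross product can form; the two new stereocentres arise without control as a racemic syn/anti mixture, which is acceptable because both are erased in steps 6 and 7, and the cold quench should prevent retro-aldol cleavage and silyl migration.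

Step 6
Reactants: 14 the aldol from step 5
Product: 15 1-[5-methoxy-2,4-bis(triisopropylsilyloxy)phenyl]-2-(prenyloxy)-3-[4-(prenyloxy)phenyl]propane-1,3-dione (racemic)
Conditions: Dess–Martin periodinane, CH2Cl2, 0 → 20 °C
Reagents that add atoms: none
Why: Dess–Martin oxidation of the secondary benzylic alcohol to the ketone under near-neutral conditions, which should spare the silyl ethers and the prenyl alkenes; the remaining stereocentre between the carbonyl groups is racemic and disappears in step 7.

Step 7
Reactants: 15 1-[5-methoxy-2,4-bis(triisopropylsilyloxy)phenyl]-2-(prenyloxy)-3-[4-(prenyloxy)phenyl]propane-1,3-dione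
Product: 16 8-methoxy-3-(prenyloxy)-2-[4-(prenyloxy)phenyl]-5,7-bis(triisopropylsilyloxy)-4H-chromen-4-one
Conditions: glassy carbon anode, Pt cathode, undivided cell, constant current (2 mA cm−2, 2.2 F mol−1), [MeN(n-Bu)3][MeOSO3] (0.05 M), HFIP/CH2Cl2 9:1, 0.01 M in 15, 20 °C
Reagents that add atoms: none
Why: Proposed new method: the anode should remove one electron from the trioxygenated ring A, the most easily oxidised π-system of 15 (ring B and the un-ionised dicarbonyl unit are acyl-deactivated and the alkenes lie higher), and HFIP both stabilises this radical cation and breaks the internal hydrogen bond of the enol, so that the oxygen of the carbonyl group on the ring B side (as enol, or as carbonyl followed by loss of the C2 proton) can add to the ortho C–H carbon; a second electron transfer gives a cyclohexadienyl cation stabilised by the neighbouring methoxy group, which loses its proton to rearomatise, while the protons are reduced to H2 at the cathode. The nearest known reaction types are anodic C–H/heteroatom–H ring closures onto electron-rich arenes (anilides to benzoxazoles, biaryl carboxylic acids to benzocoumarins), oxidant-driven closure of α-aryl ketone enols to benzofurans and, for the same bond by another mechanism, the copper-catalysed cyclisation of 2-haloaryl 1,3-diketones to flavones. Ring C closes in a six-membered mode, formally 6-endo-trig with respect to the C4a–C8a bond of ring A, which stays in the new ring. No stereocentre is formed and the labile one at C2 of 15 becomes trigonal. The step needs site selectivity for C8a over ipso attack at the silyloxy-bearing carbon (future C5) and over intermolecular coupling at the future C6–H, and chemoselectivity for ring A over the prenyl alkenes and the enol: C8a is the only C–H ortho to the acyl group and the only carbon the oxygen can reach through a six-membered ring without expelling a substituent, the TIPS groups shield C5 and C6, and low current density, high dilution and a charge near 2 F per mole limit alkene oxidation and over-oxidation of 16.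

Step 8
Reactants: 16 8-methoxy-3-(prenyloxy)-2-[4-(prenyloxy)phenyl]-5,7-bis(triisopropylsilyloxy)-4H-chromen-4-one
Product: 17 5,7-dihydroxy-8-methoxy-3-(prenyloxy)-2-[4-(prenyloxy)phenyl]-4H-chromen-4-one (target)
Conditions: n-Bu4NF (2.5 equiv), AcOH (2.5 equiv), THF, 0 → 20 °C
Reagents that add atoms: none
Why: Fluoride-induced cleavage of the two aryl silyl ethers (strong Si–F bond, phenoxide as leaving group), buffered with acetic acid so that the prenyl ethers, the methyl ether and the chromone ring, all inert to fluoride, see neither strong base nor strong acid.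

Compound list
1 | 2,4-dihydroxy-5-methoxybenzaldehyde | COc1cc(C=O)c(O)cc1O | starting material
2 | 5-methoxy-2,4-bis(triisopropylsilyloxy)benzaldehyde | COc1cc(C=O)c(O[Si](C(C)C)(C(C)C)C(C)C)cc1O[Si](C(C)C)(C(C)C)C(C)C | intermediate
3 | 4-bromophenol | Oc1ccc(Br)cc1 | starting material
4 | prenyl bromide (1-bromo-3-methylbut-2-ene) | CC(C)=CCBr | starting material
5 | 1-bromo-4-(prenyloxy)benzene | CC(C)=CCOc1ccc(Br)cc1 | intermediate
6 | prenol (3-methylbut-2-en-1-ol) | CC(C)=CCO | starting material
7 | 2-chloro-N-methoxy-N-methylacetamide | CON(C)C(=O)CCl | starting material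
8 | sodium 3-methylbut-2-en-1-olate (formed in the flask) | [Na+].[O-]CC=C(C)C | intermediate
9 | N-methoxy-N-methyl-2-(prenyloxy)acetamide | CON(C)C(=O)COCC=C(C)C | intermediate
10 | [4-(prenyloxy)phenyl]lithium (formed in the flask) | [Li]c1ccc(OCC=C(C)C)cc1 | intermediate
11 | lithium 1-[methoxy(methyl)amino]-2-(prenyloxy)-1-[4-(prenyloxy)phenyl]ethan-1-olate, racemic (formed in the flask) | [Li]OC(COCC=C(C)C)(N(C)OC)c1ccc(OCC=C(C)C)cc1 | intermediate
12 | 2-(prenyloxy)-1-[4-(prenyloxy)phenyl]ethan-1-one | CC(C)=CCOCC(=O)c1ccc(OCC=C(C)C)cc1 | intermediate
13 | lithium (Z)-2-(prenyloxy)-1-[4-(prenyloxy)phenyl]ethen-1-olate, chelated enolate (formed in the flask) | [Li]O/C(=C\OCC=C(C)C)c1ccc(OCC=C(C)C)cc1 | intermediate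
14 | 3-hydroxy-3-[5-methoxy-2,4-bis(triisopropylsilyloxy)phenyl]-2-(prenyloxy)-1-[4-(prenyloxy)phenyl]propan-1-one, racemic mixture of syn and anti diastereomers | COc1cc(C(O)C(OCC=C(C)C)C(=O)c2ccc(OCC=C(C)C)cc2)c(O[Si](C(C)C)(C(C)C)C(C)C)cc1O[Si](C(C)C)(C(C)C)C(C)C | intermediate
15 | 1-[5-methoxy-2,4-bis(triisopropylsilyloxy)phenyl]-2-(prenyloxy)-3-[4-(prenyloxy)phenyl]propane-1,3-dione, racemic and configurationally labile at C2 | COc1cc(C(=O)C(OCC=C(C)C)C(=O)c2ccc(OCC=C(C)C)cc2)c(O[Si](C(C)C)(C(C)C)C(C)C)cc1O[Si](C(C)C)(C(C)C)C(C)C | intermediate
16 | 8-methoxy-3-(prenyloxy)-2-[4-(prenyloxy)phenyl]-5,7-bis(triisopropylsilyloxy)-4H-chromen-4-one | COc1c(O[Si](C(C)C)(C(C)C)C(C)C)cc(O[Si](C(C)C)(C(C)C)C(C)C)c2c(=O)c(OCC=C(C)C)c(-c3ccc(OCC=C(C)C)cc3)oc12 | intermediate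
17 | 5,7-dihydroxy-8-methoxy-3-(prenyloxy)-2-[4-(prenyloxy)phenyl]-4H-chromen-4-one | COc1c(O)cc(O)c2c(=O)c(OCC=C(C)C)c(-c3ccc(OCC=C(C)C)cc3)oc12 | target

Total step count: 8.
Longest linear sequence: 6 steps (step 2 or step 3, then steps 4, 5, 6, 7 and 8).

Steps most likely to fail

Step 7 (new method). Several things may go wrong:
- the ring A radical cation may be trapped at the silyloxy-bearing carbon with loss of that oxygen substituent;
- the enol may be oxidised instead, with fragmentation of the enol prenyl ether;
- the electron-rich product may be oxidised further;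
- silyl groups may be lost at the anode.

The fallback uses known chemistry, sets out from aldehyde 2 and comes back at flavone 16. Aldehyde 2 is treated with LiN(Me)CH2CH2NMe2 in THF to give the lithium α-amino alkoxide F1. This directs n-BuLi to the only C–H ortho to the masked formyl group, which is also ortho to the methoxy group, giving the aryllithium F2. I2 and aqueous work-up then give 2-iodo-3-methoxy-4,6-bis(triisopropylsilyloxy)benzaldehyde F3 (directed ortho-metalation of a benzaldehyde through its α-amino alkoxide). Addition of enolate 13 under the conditions of step 5 gives the iodo aldol F4, and Dess–Martin oxidation gives the iodo diketone F5. CuI (monovalent copper, catalytic) with 1,10-phenanthroline and K3PO4 in toluene at 80 °C then forms the same O1–C8a bond by intramolecular Ullmann-type O-arylation of the diketonate, the established closure of 2-haloaryl 1,3-diketones to flavones, and delivers 16.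

Step 5. The ortho silyl group may migrate from the phenol oxygen to the new alkoxide, the aldolate may revert on warming, or the allyloxy enolate may undergo [2,3]-Wittig rearrangement before it meets the aldehyde. The fallback sets out from aldehyde 2 and comes back at diketone 15, bypassing 14 and step 6. Pinnick oxidation of 2 (NaClO2, NaH2PO4, 2-methylbut-2-ene, t-BuOH/H2O) gives 5-methoxy-2,4-bis(triisopropylsilyloxy)benzoic acid F6. 1,1′-Carbonyldiimidazole in THF converts it into the acyl imidazolide F7. This is added at −78 °C to two equivalents of enolate 13 (the second equivalent is consumed by the more acidic product), so that Claisen-type C-acylation gives 15 directly, with no alkoxide present to accept a silyl group.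

Step 4. The basic aryllithium may deprotonate the amide next to the ether oxygen instead of adding to it, or halogen–metal exchange may be incomplete, returning starting materials. The fallback sets out from prenyl bromide 4 and comes back at ketone 12. Commercial 2-hydroxy-1-(4-hydroxyphenyl)ethanone is alkylated at the more acidic phenol with 4 and K2CO3 in acetone to give 2-hydroxy-1-[4-(prenyloxy)phenyl]ethan-1-one F8. The ketol hydroxyl is then etherified with a second portion of 4 and Ag2O in CH2Cl2, a non-basic alkylation that avoids enolate chemistry of the hydroxy ketone, giving 12 without any organometallic step.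

Further compounds
F1 | step 7 | lithium [5-methoxy-2,4-bis(triisopropylsilyloxy)phenyl]{[2-(dimethylamino)ethyl](methyl)amino}methanolate (formed in the flask) | [Li]OC(N(C)CCN(C)C)c1cc(OC)c(O[Si](C(C)C)(C(C)C)C(C)C)cc1O[Si](C(C)C)(C(C)C)C(C)C
F2 | step 7 | ortho-lithiated derivative of F1, lithium on the ring carbon between the methoxy-bearing and the benzylic-substituted carbons (formed in the flask) | [Li]OC(N(C)CCN(C)C)c1c([Li])c(OC)c(O[Si](C(C)C)(C(C)C)C(C)C)cc1O[Si](C(C)C)(C(C)C)C(C)C
F3 | step 7 | 2-iodo-3-methoxy-4,6-bis(triisopropylsilyloxy)benzaldehyde | COc1c(I)c(C=O)c(O[Si](C(C)C)(C(C)C)C(C)C)cc1O[Si](C(C)C)(C(C)C)C(C)C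
F4 | step 7 | 3-hydroxy-3-[2-iodo-3-methoxy-4,6-bis(triisopropylsilyloxy)phenyl]-2-(prenyloxy)-1-[4-(prenyloxy)phenyl]propan-1-one, racemic mixture of diastereomers | COc1c(I)c(C(O)C(OCC=C(C)C)C(=O)c2ccc(OCC=C(C)C)cc2)c(O[Si](C(C)C)(C(C)C)C(C)C)cc1O[Si](C(C)C)(C(C)C)C(C)C
F5 | step 7 | 1-[2-iodo-3-methoxy-4,6-bis(triisopropylsilyloxy)phenyl]-2-(prenyloxy)-3-[4-(prenyloxy)phenyl]propane-1,3-dione, racemic | COc1c(I)c(C(=O)C(OCC=C(C)C)C(=O)c2ccc(OCC=C(C)C)cc2)c(O[Si](C(C)C)(C(C)C)C(C)C)cc1O[Si](C(C)C)(C(C)C)C(C)C
F6 | step 5 | 5-methoxy-2,4-bis(triisopropylsilyloxy)benzoic acid | COc1cc(C(O)=O)c(O[Si](C(C)C)(C(C)C)C(C)C)cc1O[Si](C(C)C)(C(C)C)C(C)C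
F7 | step 5 | (1H-imidazol-1-yl)[5-methoxy-2,4-bis(triisopropylsilyloxy)phenyl]methanone | COc1cc(C(=O)n2ccnc2)c(O[Si](C(C)C)(C(C)C)C(C)C)cc1O[Si](C(C)C)(C(C)C)C(C)C
F8 | step 4 | 2-hydroxy-1-[4-(prenyloxy)phenyl]ethan-1-one | CC(C)=CCOc1ccc(C(=O)CO)cc1
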